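**Retrosynthetic overview** (labdane numbering; ring A = C1–C5, C10; ring B = C5–C10)
1. The target is (4S,5R,9S,10R,13R)-13-hydroxylabd-8(17)-ene-15,19-dioic acid. Both acids come from methyl esters at the end, and the C13 carbinol comes from formal asymmetric hydration of a (13E)-enoate made from a C13 methyl ketone.
2. The C18 methyl group is put on C4 last in ring A, by alkylating the ester enolate obtained from a C3=C4–C19 enoate.
3. Key disconnection: C1–C2 and C5–C10 are cut together. The enabling feature is that C2–C3–C4–C5 of ring A, with the C19 carboxyl on C4, is a 2-(alkoxycarbonyl)-1,3-diene retron, that C10 with C20 and C1 is an isopropenyl group, and that the ring-B chain C6–C7–C8(=C17)–C9 tethers the two, so one intramolecular Diels–Alder reaction closes rings A and B at once under control of C9.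
4. The triene comes from (S)-limonene. Cleaving its ring C=C gives a chain that already holds C9 as a stereocentre, the isopropenyl dienophile (C10, C1, C20) and C11–C13/C16 as a methyl ketone; C17 is added by α-methylenation, C6/C5 by a Claisen rearrangement, C4/C19 and C3/C2 by bromo-olefination and Stille coupling.
5. Ring order: the limonene ring is opened in step 1; rings A and B are formed together in step 9; no other carbocycle is made.

Key step: step 9

Assumption: the hand of the chiral bisphosphine in step 13 is assigned beforehand on a simple (E)-3-methylalk-2-enoate, and the antipode is used if the model shows the opposite sense.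

Step 1
Reactants: 1 (S)-(−)-limonene; 2 3-chloroperoxybenzoic acid; 3 water
Product: 6 (3S)-6-oxo-3-(prop-1-en-2-yl)heptanal, via limonene 1,2-oxide 4 (not isolated), via limonene-1,2-diol 5 (not isolated)
Conditions: mCPBA (1.0 equiv), CH2Cl2, 0 °C; then H5IO6, THF/H2O, 0 to 23 °C
Reagents that add atoms: 3-chloroperoxybenzoic acid OOC(=O)c1cccc(Cl)c1 (one carbonyl oxygen); water O (the other carbonyl oxygen)
Why: Prilezhaev epoxidation picks the trisubstituted ring alkene over the isopropenyl group, and periodic acid hydrolyses the epoxide and cleaves the glycol (Malaprade cleavage), so the limonene stereocentre is untouched and becomes C9.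

Step 2
Reactants: 6 (3S)-6-oxo-3-(prop-1-en-2-yl)heptanal; 7 formaldehyde
Product: 8 (3R)-2-methylidene-6-oxo-3-(prop-1-en-2-yl)heptanal
Conditions: 37% aq. CH2O, pyrrolidine (10 mol%), propionic acid (10 mol%), i-PrOH, 45 °C
Reagents that add atoms: formaldehyde C=O
Why: Amine-catalysed Mannich condensation/elimination (aldehyde α-methylenation) acts on the aldehyde only, since the methyl ketone forms no enamine under these conditions, and installs C17 on C8 without touching the bonds at C9.

Step 3
Reactants: 8 (3R)-2-methylidene-6-oxo-3-(prop-1-en-2-yl)heptanal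
Product: 9 (5R)-6-(hydroxymethyl)-5-(prop-1-en-2-yl)hept-6-en-2-one
Conditions: LiAlH(OtBu)3, THF, −78 to −40 °C
Reagents that add atoms: none
Why: Chemoselective 1,2-reduction, because the bulky alkoxyaluminium hydride reduces an aldehyde much faster than a ketone at low temperature and does not add in conjugate fashion.

Step 4
Reactants: 9 (5R)-6-(hydroxymethyl)-5-(prop-1-en-2-yl)hept-6-en-2-one; 10 ethylene glycol
Product: 11 (3R)-2-methylidene-5-(2-methyl-1,3-dioxolan-2-yl)-3-(prop-1-en-2-yl)pentan-1-ol
Conditions: ethylene glycol, PPTS (cat.), benzene, reflux (Dean–Stark)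
Reagents that add atoms: ethylene glycol OCCO
Why: Acid-catalysed ketalisation with water removal masks the C13 ketone against the bases and the dissolving metal of steps 7, 10 and 12, the mild pyridinium acid leaving the allylic alcohol and the skipped diene alone.

Step 5
Reactants: 11 (3R)-2-methylidene-5-(2-methyl-1,3-dioxolan-2-yl)-3-(prop-1-en-2-yl)pentan-1-ol; 12 ethyl vinyl ether
Product: 14 (5R)-4-methylidene-7-(2-methyl-1,3-dioxolan-2-yl)-5-(prop-1-en-2-yl)heptanal, via allyl vinyl ether 13 (not isolated)
Conditions: ethyl vinyl ether (solvent), Hg(OAc)2 (10 mol%), reflux; K2CO3, concentrate; PhMe, 150 °C, sealed tube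
Reagents that add atoms: ethyl vinyl ether C=COCC
Why: Mercury-catalysed transvinylation followed by Claisen [3,3] rearrangement adds C6 and C5 (as the aldehyde); because both termini of the 2-substituted allyl unit are CH2, the rearrangement regenerates the 1,1-disubstituted C8=C17 alkene without any regiochemical choice and under neutral conditions.

Step 6
Reactants: 15 methyl bis(2,2,2-trifluoroethoxy)phosphorylacetate (Still–Gennari reagent); 16 bromine
Product: 18 methyl 2-[bis(2,2,2-trifluoroethoxy)phosphoryl]-2-bromoacetate, via dibromophosphonoacetate 17 (not isolated)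
Conditions: Br2, aq. NaOH, 0 °C; then SnCl2·2H2O, EtOH/H2O, 0 °C
Reagents that add atoms: bromine BrBr
Why: Exhaustive base-mediated α-bromination of the activated methylene followed by reductive monodebromination with SnCl2 avoids the mono/di mixture that direct monobromination of so acidic a methylene would give.

Step 7
Reactants: 14 (5R)-4-methylidene-7-(2-methyl-1,3-dioxolan-2-yl)-5-(prop-1-en-2-yl)heptanal; 18 methyl 2-[bis(2,2,2-trifluoroethoxy)phosphoryl]-2-bromoacetate
Product: 19 methyl (2E,7R)-2-bromo-6-methylidene-9-(2-methyl-1,3-dioxolan-2-yl)-7-(prop-1-en-2-yl)non-2-enoate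
Conditions: 18, KOtBu, 18-crown-6, THF, −78 °C; then 14
Reagents that add atoms: methyl 2-[bis(2,2,2-trifluoroethoxy)phosphoryl]-2-bromoacetate COC(=O)C(Br)P(=O)(OCC(F)(F)F)OCC(F)(F)F
Why: Horner–Wadsworth–Emmons olefination with the electron-poor bis(trifluoroethyl) α-bromophosphonate is under kinetic control and should place the chain cis to the ester and trans to bromine (2E), the geometry the diene needs.

Step 8
Reactants: 19 methyl (2E,7R)-2-bromo-6-methylidene-9-(2-methyl-1,3-dioxolan-2-yl)-7-(prop-1-en-2-yl)non-2-enoate; 20 tributyl(vinyl)stannane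
Product: 21 methyl (2Z,7R)-2-ethenyl-6-methylidene-9-(2-methyl-1,3-dioxolan-2-yl)-7-(prop-1-en-2-yl)non-2-enoate
Conditions: Pd2(dba)3 (2.5 mol%), AsPh3 (10 mol%), NMP, 40 °C; product kept cold with BHT and used at once
Reagents that add atoms: tributyl(vinyl)stannane C=C[Sn](CCCC)(CCCC)CCCC
Why: Stille coupling of the α-bromoacrylate proceeds with retention of alkene geometry, so the vinyl group (C3, C2) ends up trans to the chain and the 2-(methoxycarbonyl)-1,3-diene is formed below the temperature of any cycloaddition.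

Step 9
Reactants: 21 methyl (2Z,7R)-2-ethenyl-6-methylidene-9-(2-methyl-1,3-dioxolan-2-yl)-7-(prop-1-en-2-yl)non-2-enoate
Product: 22 methyl (4aR,5S,8aR)-4a-methyl-6-methylidene-5-[2-(2-methyl-1,3-dioxolan-2-yl)ethyl]-3,4,4a,5,6,7,8,8a-octahydronaphthalene-1-carboxylate
Conditions: PhMe (0.005 M), BHT (10 mol%), 190 °C, sealed tube
Reagents that add atoms: none
Why: Concerted thermal type-1 intramolecular Diels–Alder reaction in which the s-cis 2-vinyl enoate (C2=C3–C4=C5) adds suprafacially across the isopropenyl C10=C1 to form C1–C2 and C5–C10 and leave the ring-A double bond at C3=C4; the closest known reaction type is the thermal cycloaddition of 1,7,9-decatrienes carrying a methyl group on the inner dienophile carbon, which gives angular-methyl trans-decalins. Ring A is closed as the new cyclohexene of the [4+2] event, and ring B is closed in the same event by the C5–C10 bond as the fused six-membered ring over the four-atom tether C6–C7–C8–C9, whose length allows only the fused and not the bridged mode. C5 and C10 are set together: the trans ring fusion should come from the transition state with the tether exo, where only the C10 methyl group lies under the diene while the branched C9 and the ester stay apart, and the face is fixed by C9, whose C11 chain sits pseudo-equatorial on the chair-like tether and anti to the forming C5–C10 bond, which puts C20 cis to the side chain (5R,10R from 9S in labdane numbering). The step needs trans over cis fusion, one diene face and intra- over intermolecular reaction; the first two rest on the C10 methyl group and the limonene-derived C9 stereocentre, the third on high dilution with a radical inhibitor and on the diene geometry from steps 7 and 8 (chain trans to vinyl), which can reach s-cis, cannot undergo a 1,5-hydrogen shift and makes the acrylate unit a poor partner for dimerisation. No Lewis acid is used, because activating the ester would favour stepwise attack of C1 on C5 (ene or [2+2] manifold) over the tether-enforced C1–C2/C5–C10 pairing.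

Step 10
Reactants: 22 methyl (4aR,5S,8aR)-4a-methyl-6-methylidene-5-[2-(2-methyl-1,3-dioxolan-2-yl)ethyl]-3,4,4a,5,6,7,8,8a-octahydronaphthalene-1-carboxylate; 23 iodomethane
Product: 25 methyl (1S,4aR,5S,8aR)-1,4a-dimethyl-6-methylidene-5-[2-(2-methyl-1,3-dioxolan-2-yl)ethyl]decahydronaphthalene-1-carboxylate, via lithium ester enolate 24 (not isolated)
Conditions: Li (2.2 equiv), NH3(l)/THF, −78 °C; then MeI, −78 to −33 °C
Reagents that add atoms: iodomethane CI
Why: Dissolving-metal reductive alkylation of the α,β-unsaturated ester generates the C4 enolate regiospecifically, and iodomethane should enter on the equatorial α-face, away from the axial C10 methyl group, leaving the ester axial (4S, the 19-oate series); the isolated alkene and the ketal are inert.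

Step 11
Reactants: 25 methyl (1S,4aR,5S,8aR)-1,4a-dimethyl-6-methylidene-5-[2-(2-methyl-1,3-dioxolan-2-yl)ethyl]decahydronaphthalene-1-carboxylate; 3 water
Product: 26 methyl (1S,4aR,5S,8aR)-1,4a-dimethyl-6-methylidene-5-(3-oxobutyl)decahydronaphthalene-1-carboxylate
Conditions: 1 M aq. HCl, THF, 23 °C
Reagents that add atoms: water O
Why: Acid-catalysed ketal hydrolysis with dilute acid at room temperature frees the C13 ketone; it is mild enough that the exocyclic alkene should not migrate and the hindered ester should not hydrolyse.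

Step 12
Reactants: 26 methyl (1S,4aR,5S,8aR)-1,4a-dimethyl-6-methylidene-5-(3-oxobutyl)decahydronaphthalene-1-carboxylate; 27 trimethyl phosphonoacetate
Product: 28 methyl (1S,4aR,5S,8aR)-5-[(3E)-5-methoxy-3-methyl-5-oxopent-3-en-1-yl]-1,4a-dimethyl-6-methylidenedecahydronaphthalene-1-carboxylate (dimethyl agathate)
Conditions: NaH, THF, 0 to 65 °C; (13E) isomer separated on AgNO3-impregnated SiO2
Reagents that add atoms: trimethyl phosphonoacetate COC(=O)CP(=O)(OC)OC
Why: Horner–Wadsworth–Emmons olefination of the methyl ketone adds C14 and C15 and should favour the (13E)-enoate, which is separated from the minor (13Z) isomer because the two would lead to opposite configurations at C13 in step 13; the C19 ester has no α-hydrogen and is not affected by the base.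

Step 13
Reactants: 28 dimethyl agathate; 29 bis(pinacolato)diboron; 30 sodium perborate
Product: 32 methyl (1S,4aR,5S,8aR)-5-[(3R)-3-hydroxy-5-methoxy-3-methyl-5-oxopentyl]-1,4a-dimethyl-6-methylidenedecahydronaphthalene-1-carboxylate, via tertiary pinacol boronate 31 (not isolated)
Conditions: CuCl (5 mol%), (R,R)-QuinoxP* (6 mol%), NaOtBu (10 mol%), B2pin2, MeOH (2 equiv), THF, 23 °C; then NaBO3·4H2O, THF/H2O, 23 °C
Reagents that add atoms: sodium perborate [Na+].[O-]OB=O (hydroxyl oxygen); bis(pinacolato)diboron CC1(C)OB(OC1(C)C)B1OC(C)(C)C(C)(C)O1 (boron of 31 only, not kept in 32)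
Why: Copper-catalysed enantioselective conjugate borylation of a β,β-disubstituted enoate sets C13 by catalyst control over the faces of the geometrically pure (13E)-alkene, and perborate oxidation replaces boron by hydroxyl with retention to give 13R; the unactivated exocyclic alkene and the saturated C19 ester do not react.

Step 14
Reactants: 32 methyl (1S,4aR,5S,8aR)-5-[(3R)-3-hydroxy-5-methoxy-3-methyl-5-oxopentyl]-1,4a-dimethyl-6-methylidenedecahydronaphthalene-1-carboxylate
Product: 33 (1S,4aR,5S,8aR)-5-[(3R)-4-carboxy-3-hydroxy-3-methylbutyl]-1,4a-dimethyl-6-methylidenedecahydronaphthalene-1-carboxylic acid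
Conditions: NaSEt, DMF, 80 °C; then 1 M aq. HCl
Reagents that add atoms: none
Why: Thiolate SN2 O-demethylation attacks the methyl groups, not the carbonyls, so the hindered axial C19 ester and the C15 ester are both cleaved without the strongly basic or acidic hydrolysis that would risk retro-aldol cleavage or dehydration of the tertiary β-hydroxy acid.

**Compound list**
1 | (S)-(−)-limonene, (4S)-1-methyl-4-(prop-1-en-2-yl)cyclohex-1-ene | CC1=CC[C@H](CC1)C(C)=C | starting material
2 | 3-chloroperoxybenzoic acid | OOC(=O)c1cccc(Cl)c1 | starting material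
3 | water | O | starting material
4 | (4S)-limonene 1,2-oxide (cis/trans mixture) | CC12OC1C[C@H](CC2)C(C)=C | intermediate (not isolated)
5 | (4S)-p-menth-8-ene-1,2-diol | CC1(O)C(O)C[C@H](CC1)C(C)=C | intermediate (not isolated)
6 | (3S)-6-oxo-3-(prop-1-en-2-yl)heptanal | O=CC[C@H](CCC(C)=O)C(C)=C | intermediate
7 | formaldehyde | C=O | starting material
8 | (3R)-2-methylidene-6-oxo-3-(prop-1-en-2-yl)heptanal | O=CC(=C)[C@H](CCC(C)=O)C(C)=C | intermediate
9 | (5R)-6-(hydroxymethyl)-5-(prop-1-en-2-yl)hept-6-en-2-one | OCC(=C)[C@H](CCC(C)=O)C(C)=C | intermediate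
10 | ethylene glycol | OCCO | starting material
11 | (3R)-2-methylidene-5-(2-methyl-1,3-dioxolan-2-yl)-3-(prop-1-en-2-yl)pentan-1-ol | OCC(=C)[C@H](CCC1(C)OCCO1)C(C)=C | intermediate
12 | ethyl vinyl ether | C=COCC | starting material
13 | 2-[(3R)-4-[(ethenyloxy)methyl]-3-(prop-1-en-2-yl)pent-4-en-1-yl]-2-methyl-1,3-dioxolane | C=COCC(=C)[C@H](CCC1(C)OCCO1)C(C)=C | intermediate (not isolated)
14 | (5R)-4-methylidene-7-(2-methyl-1,3-dioxolan-2-yl)-5-(prop-1-en-2-yl)heptanal | O=CCCC(=C)[C@H](CCC1(C)OCCO1)C(C)=C | intermediate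
15 | methyl bis(2,2,2-trifluoroethoxy)phosphorylacetate | COC(=O)CP(=O)(OCC(F)(F)F)OCC(F)(F)F | starting material
16 | bromine | BrBr | starting material
17 | methyl 2-[bis(2,2,2-trifluoroethoxy)phosphoryl]-2,2-dibromoacetate | COC(=O)C(Br)(Br)P(=O)(OCC(F)(F)F)OCC(F)(F)F | intermediate (not isolated)
18 | methyl 2-[bis(2,2,2-trifluoroethoxy)phosphoryl]-2-bromoacetate | COC(=O)C(Br)P(=O)(OCC(F)(F)F)OCC(F)(F)F | intermediate
19 | methyl (2E,7R)-2-bromo-6-methylidene-9-(2-methyl-1,3-dioxolan-2-yl)-7-(prop-1-en-2-yl)non-2-enoate | COC(=O)/C(Br)=C\CCC(=C)[C@H](CCC1(C)OCCO1)C(C)=C | intermediate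
20 | tributyl(vinyl)stannane | C=C[Sn](CCCC)(CCCC)CCCC | starting material
21 | methyl (2Z,7R)-2-ethenyl-6-methylidene-9-(2-methyl-1,3-dioxolan-2-yl)-7-(prop-1-en-2-yl)non-2-enoate | COC(=O)/C(C=C)=C\CCC(=C)[C@H](CCC1(C)OCCO1)C(C)=C | intermediate
22 | methyl (4aR,5S,8aR)-4a-methyl-6-methylidene-5-[2-(2-methyl-1,3-dioxolan-2-yl)ethyl]-3,4,4a,5,6,7,8,8a-octahydronaphthalene-1-carboxylate | C=C1CC[C@@H]2[C@](C)(CCC=C2C(=O)OC)[C@H]1CCC1(C)OCCO1 | intermediate
23 | iodomethane | CI | starting material
24 | lithium enolate of the C4 ester (C4=C(OLi)OMe) | C=C1CC[C@@H]2[C@](C)(CCCC2=C([O-])OC)[C@H]1CCC1(C)OCCO1.[Li+] | intermediate (not isolated)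
25 | methyl (1S,4aR,5S,8aR)-1,4a-dimethyl-6-methylidene-5-[2-(2-methyl-1,3-dioxolan-2-yl)ethyl]decahydronaphthalene-1-carboxylate | C=C1CC[C@@H]2[C@](C)(CCC[C@]2(C)C(=O)OC)[C@H]1CCC1(C)OCCO1 | intermediate
26 | methyl (1S,4aR,5S,8aR)-1,4a-dimethyl-6-methylidene-5-(3-oxobutyl)decahydronaphthalene-1-carboxylate | C=C1CC[C@@H]2[C@](C)(CCC[C@]2(C)C(=O)OC)[C@H]1CCC(C)=O | intermediate
27 | trimethyl phosphonoacetate | COC(=O)CP(=O)(OC)OC | starting material
28 | dimethyl agathate, methyl (1S,4aR,5S,8aR)-5-[(3E)-5-methoxy-3-methyl-5-oxopent-3-en-1-yl]-1,4a-dimethyl-6-methylidenedecahydronaphthalene-1-carboxylate | C=C1CC[C@@H]2[C@](C)(CCC[C@]2(C)C(=O)OC)[C@H]1CC/C(C)=C/C(=O)OC | intermediate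
29 | bis(pinacolato)diboron | CC1(C)OB(OC1(C)C)B1OC(C)(C)C(C)(C)O1 | starting material
30 | sodium perborate | [Na+].[O-]OB=O | starting material
31 | methyl (1S,4aR,5S,8aR)-5-[(3S)-5-methoxy-3-methyl-5-oxo-3-(4,4,5,5-tetramethyl-1,3,2-dioxaborolan-2-yl)pentyl]-1,4a-dimethyl-6-methylidenedecahydronaphthalene-1-carboxylate | C=C1CC[C@@H]2[C@](C)(CCC[C@]2(C)C(=O)OC)[C@H]1CC[C@@](C)(B1OC(C)(C)C(C)(C)O1)CC(=O)OC | intermediate (not isolated)
32 | methyl (1S,4aR,5S,8aR)-5-[(3R)-3-hydroxy-5-methoxy-3-methyl-5-oxopentyl]-1,4a-dimethyl-6-methylidenedecahydronaphthalene-1-carboxylate | C=C1CC[C@@H]2[C@](C)(CCC[C@]2(C)C(=O)OC)[C@H]1CC[C@@](C)(O)CC(=O)OC | intermediate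
33 | (1S,4aR,5S,8aR)-5-[(3R)-4-carboxy-3-hydroxy-3-methylbutyl]-1,4a-dimethyl-6-methylidenedecahydronaphthalene-1-carboxylic acid, (4S,5R,9S,10R,13R)-13-hydroxylabd-8(17)-ene-15,19-dioic acid | C=C1CC[C@@H]2[C@](C)(CCC[C@]2(C)C(=O)O)[C@H]1CC[C@@](C)(O)CC(=O)O | target

**Total step count:** 14
**Longest linear sequence:** 13 steps (steps 1–5 and 7–14 from 1; step 6 prepares reagent 18)

**Steps most likely to fail**

Step 9. What may go wrong: intermolecular [4+2] dimerisation or oligomerisation of the ester-bearing diene outrunning the slow intramolecular addition to the unactivated 1,1-disubstituted alkene, and loss of trans/facial selectivity at the temperature needed. Fallback, setting out from 14 and coming back at 22: the cycloaddition is run on a diene without the acrylate unit and the ester is introduced afterwards. Aldehyde 14 is treated with CBr4/PPh3 (CH2Cl2, 0 °C) to give the 1,1-dibromoalkene (6R)-1,1-dibromo-5-methylidene-8-(2-methyl-1,3-dioxolan-2-yl)-6-(prop-1-en-2-yl)oct-1-ene F1. A trans-selective Stille coupling with 20 (Pd2(dba)3, tri(2-furyl)phosphine, PhMe, 80 °C) replaces only the bromine trans to the chain and gives (3Z,8R)-3-bromo-7-methylidene-10-(2-methyl-1,3-dioxolan-2-yl)-8-(prop-1-en-2-yl)deca-1,3-diene F2. Thermal intramolecular Diels–Alder reaction of this 2-bromodiene under the conditions of step 9 gives the ring-A vinyl bromide 2-{2-[(1S,4aR,8aR)-5-bromo-8a-methyl-2-methylidene-1,2,3,4,4a,7,8,8a-octahydronaphthalen-1-yl]ethyl}-2-methyl-1,3-dioxolane F3. Methoxycarbonylation (Pd(OAc)2, dppp, CO, MeOH, Et3N, DMF, 70 °C) converts it into 22.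

Step 13. What may go wrong: insufficient discrimination by the copper catalyst between the methyl and CH2 substituents at the prochiral β-carbon, and carry-over of (13Z)-enoate from step 12, each giving the C13 epimer, which could not be removed later. Fallback, setting out from 28 and coming back at 33: C13 is set by reagent-controlled epoxidation. Both esters of 28 are reduced with i-Bu2AlH (excess, CH2Cl2, −78 to 23 °C) to (4S,5R,9S,10R,13E)-labda-8(17),13-diene-15,19-diol F4. Sharpless asymmetric epoxidation of its allylic alcohol (Ti(OiPr)4, D-(−)-diethyl tartrate, t-BuOOH, 4 Å sieves, CH2Cl2, −20 °C) gives (4S,5R,9S,10R,13R,14R)-13,14-epoxylabd-8(17)-ene-15,19-diol F5. NaAlH2(OCH2CH2OMe)2 (THF, 0 °C) opens the epoxy alcohol at C14 to (4S,5R,9S,10R,13R)-labd-8(17)-ene-13,15,19-triol F6. Dess–Martin oxidation of both primary alcohols gives (4S,5R,9S,10R,13R)-13-hydroxylabd-8(17)-ene-15,19-dial F7, and NaClO2/NaH2PO4/2-methylbut-2-ene oxidation gives 33 directly.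

Step 10. What may go wrong: over-reduction of the ester by the dissolving metal, protonation of the enolate before it is alkylated, or reductive dimerisation at the β-carbon. Fallback, setting out from 22 and coming back at 25: reduction and alkylation are separated. Conjugate reduction with Mg in MeOH (23 °C) gives the saturated ester methyl (4aS,5S,8aS)-4a-methyl-6-methylidene-5-[2-(2-methyl-1,3-dioxolan-2-yl)ethyl]decahydronaphthalene-1-carboxylate (C1 epimers) F8. Deprotonation with LiN(iPr)2 (THF/HMPA, −78 °C) and alkylation of the enolate with 23 from the equatorial face (−78 to 0 °C) gives 25.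

**Further compounds**
F1 | step 9 | (6R)-1,1-dibromo-5-methylidene-8-(2-methyl-1,3-dioxolan-2-yl)-6-(prop-1-en-2-yl)oct-1-ene | BrC(Br)=CCCC(=C)[C@H](CCC1(C)OCCO1)C(C)=C
F2 | step 9 | (3Z,8R)-3-bromo-7-methylidene-10-(2-methyl-1,3-dioxolan-2-yl)-8-(prop-1-en-2-yl)deca-1,3-diene | C=C/C(Br)=C/CCC(=C)[C@H](CCC1(C)OCCO1)C(C)=C
F3 | step 9 | 2-{2-[(1S,4aR,8aR)-5-bromo-8a-methyl-2-methylidene-1,2,3,4,4a,7,8,8a-octahydronaphthalen-1-yl]ethyl}-2-methyl-1,3-dioxolane | C=C1CC[C@@H]2[C@](C)(CCC=C2Br)[C@H]1CCC1(C)OCCO1
F4 | step 13 | (4S,5R,9S,10R,13E)-labda-8(17),13-diene-15,19-diol | C=C1CC[C@@H]2[C@](C)(CCC[C@]2(C)CO)[C@H]1CC/C(C)=C/CO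
F5 | step 13 | (4S,5R,9S,10R,13R,14R)-13,14-epoxylabd-8(17)-ene-15,19-diol | C=C1CC[C@@H]2[C@](C)(CCC[C@]2(C)CO)[C@H]1CC[C@@]1(C)O[C@@H]1CO
F6 | step 13 | (4S,5R,9S,10R,13R)-labd-8(17)-ene-13,15,19-triol | C=C1CC[C@@H]2[C@](C)(CCC[C@]2(C)CO)[C@H]1CC[C@@](C)(O)CCO
F7 | step 13 | (4S,5R,9S,10R,13R)-13-hydroxylabd-8(17)-ene-15,19-dial | C=C1CC[C@@H]2[C@](C)(CCC[C@]2(C)C=O)[C@H]1CC[C@@](C)(O)CC=O
F8 | step 10 | methyl (4aS,5S,8aS)-4a-methyl-6-methylidene-5-[2-(2-methyl-1,3-dioxolan-2-yl)ethyl]decahydronaphthalene-1-carboxylate (C1 epimers) | C=C1CC[C@@H]2[C@](C)(CCCC2C(=O)OC)[C@H]1CCC1(C)OCCO1
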